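**Retrosynthetic overview**

1. The cis-1,4-diol C3–OH/C6–OH that flanks C1=C2 is traced back to a bicyclic endoperoxide and, by retro-[4+2] loss of O2, to a cyclohexa-1,3-diene (C6=C1–C2=C3) that keeps only the cis C4–OH/C5–OBz pair. Singlet oxygen should return on the face opposite to that pair and so set C3 and C6.
2. Enabling feature: in this diene the ring C1–C6 is a 6π system closed by the single σ bond C4–C5 between two cis, oxygen-bearing sp3 carbons. That is the product of a thermal disrotatory electrocyclization of a 1,6-dioxygenated hexatriene with (E)-termini and both enol arms cis on C1=C2, and the C2–C3 bond of that triene is a vinyl–vinyl single bond.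
3. Key disconnections, made in one operation: C2–C3 by Stille coupling of a (1E,3E)-4-bromodienyl benzoate (C5, C6, C1, C2, C7) with an (E)-2-silyloxyvinylstannane (C3, C4), and C4–C5 by the ensuing 6π closure. The closure joins two aldehyde-level carbons of like polarity and forms the only carbocycle.
4. The bromodiene comes from propargyl benzoate and allyl bromide (cis-bromoallylation fixes the C1=C2 geometry, then alkene cleavage and enol benzoylation). The stannane comes from (E)-1,2-bis(tributylstannyl)ethene.
5. Ring order: carbocycle (key step), then a temporary 2,3-dioxabicyclo[2.2.2]octene (singlet oxygen), opened again by O–O reduction. The route is racemic up to the dienol, which is resolved with a lipase before the last two stereocentres are set.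

Key step: step 5

Remark: ring positions are cited with the target numbering (C1 carries the exocyclic carbon C7, C2 is the vinylic CH, C3 to C6 carry oxygen). The two racemic intermediates are named and drawn as the enantiomer that is carried on. The three starting materials are taken as commercial.

**Route**

Step 1
Reactants: 1 prop-2-yn-1-yl benzoate (propargyl benzoate); 2 allyl bromide
Product: 3 (2E)-2-(bromomethylidene)pent-4-en-1-yl benzoate
Conditions: PdBr2(PhCN)2 (3 mol %), allyl bromide (neat, excess), 20 °C
Reagents that add atoms: none
Why: Palladium-catalysed bromoallylation of an alkyne: divalent palladium adds bromine to the terminal carbon and palladium to the internal carbon in a cis sense, and insertion of allyl bromide with β-bromide elimination should give the 1-bromo-1,4-diene with bromine cis to the allyl group, which fixes the C1=C2 geometry needed later, while the absence of zerovalent palladium protects the propargylic ester.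

Step 2
Reactants: 3 (2E)-2-(bromomethylidene)pent-4-en-1-yl benzoate
Product: 4 (2E)-2-(bromomethylidene)-4-oxobutyl benzoate
Conditions: OsO4 (2 mol %), NaIO4, 2,6-lutidine, dioxane–H2O, 20 °C
Reagents that add atoms: osmium tetroxide, O=[Os](=O)(=O)=O; sodium periodate (terminal oxidant that restores the osmium oxo group), [Na+].[O-]I(=O)(=O)=O
Why: Lemieux–Johnson oxidation, in which OsO4 should dihydroxylate the terminal monosubstituted alkene much faster than the trisubstituted, bromine-deactivated one and periodate cleaves the diol to the aldehyde, with lutidine buffering against over-oxidation and no stereocentre formed.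

Step 3
Reactants: 4 (2E)-2-(bromomethylidene)-4-oxobutyl benzoate
Product: 5 (1E,3E)-3-[(benzoyloxy)methyl]-4-bromobuta-1,3-dien-1-yl benzoate
Conditions: BzCl, Et3N, DMAP (cat.), CH2Cl2, 0 to 20 °C
Reagents that add atoms: benzoyl chloride, O=C(Cl)c1ccccc1
Why: Dienol ester formation: the C6 methylene is allylic and α to the aldehyde, so amine-mediated enolisation gives the extended dienolate, which is O-benzoylated, and the (1E)-enol ester should predominate because the (1Z)-isomer suffers allylic strain against the substituents on C1, while the bromoalkene geometry is untouched.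

Step 4
Reactants: 6 (E)-1,2-bis(tributylstannyl)ethene
Product: 9 triethyl{[(E)-2-(tributylstannyl)ethenyl]oxy}silane, via stannylvinyllithium 7 (not isolated), via lithium stannylethenolate 8 (not isolated)
Conditions: n-BuLi, THF, −78 °C; t-BuOOLi (from t-BuOOH and n-BuLi), −78 to −20 °C; Et3SiCl, −78 to 0 °C
Reagents that add atoms: tert-butyl hydroperoxide (used as its lithium salt, gives one oxygen atom), CC(C)(C)OO; chlorotriethylsilane, CC[Si](Cl)(CC)CC
Why: Tin–lithium exchange of one stannyl group gives the configurationally stable (E)-vinyllithium, lithium tert-butyl peroxide transfers electrophilic oxygen to it with retention to give the (E)-aldehyde enolate, and O-silylation traps it as the silyl enol ether (oxidation of an organolithium to an enolate followed by enolate silylation).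

Step 5
Reactants: 5 (1E,3E)-3-[(benzoyloxy)methyl]-4-bromobuta-1,3-dien-1-yl benzoate; 9 triethyl{[(E)-2-(tributylstannyl)ethenyl]oxy}silane
Product: 11 rac-[(3R,4S)-3-(benzoyloxy)-4-[(triethylsilyl)oxy]cyclohexa-1,5-dien-1-yl]methyl benzoate, via hexatrienyl benzoate 10 (not isolated)
Conditions: Pd2(dba)3 (3 mol %), AsPh3, CuI (10 mol %), NMP, 45 °C; then thiol-functionalised silica, PhMe, 105 °C
Reagents that add atoms: none
Why: A Stille coupling (oxidative addition of zerovalent palladium into the C2–Br bond, CuI-assisted transmetalation from tin, reductive elimination) joins C2 to C3 with retention of both alkene geometries and gives hexatriene 10, in which the two oxygenated alkenyl arms are cis on the C1=C2 bond. On heating, 10 undergoes a thermal, disrotatory 6π-electrocyclization that makes the C4–C5 σ bond and thereby closes the six-membered carbocycle, the only ring of the target; the closest known reaction type is the tandem Stille coupling/6π-electrocyclization of (Z)-hexatrienes to cyclohexa-1,3-dienes. The new stereocentres C4 and C5 are controlled by orbital symmetry: both oxygens sit on the outside of (E)-configured termini, so disrotation brings them to the same face and only the cis isomer can form, as a racemate because the two disrotatory senses are mirror images. The union of C4 and C5, two aldehyde-level carbons of like polarity, therefore needs no reductant. The step needs chemoselective oxidative addition at the vinyl bromide in the presence of one allylic and one enol benzoate, which the much faster reaction of the C(sp2)–Br bond and the weakly donating AsPh3 ligand should secure, and it needs the (E)-geometry of both termini, which is built into 5 and 9. Palladium is sequestered on thiol silica before the mixture is heated so that the allylic benzoate of the product is not ionised, and the CH2OBz group on the central double bond favours the s-cis,s-cis conformer required for closure.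

Step 6
Reactants: 11 rac-[(3R,4S)-3-(benzoyloxy)-4-[(triethylsilyl)oxy]cyclohexa-1,5-dien-1-yl]methyl benzoate
Product: 12 rac-[(3R,4S)-3-(benzoyloxy)-4-hydroxycyclohexa-1,5-dien-1-yl]methyl benzoate
Conditions: HF·pyridine, pyridine, THF, 0 °C
Reagents that add atoms: none
Why: Fluoride-induced desilylation with pyridine-buffered HF cleaves the secondary silyl ether without generating an alkoxide, so the cis-neighbouring benzoate should not migrate and the acid-labile diene should not dehydrate, and the stereocentres are untouched.

Step 7
Reactants: 12 rac-[(3R,4S)-3-(benzoyloxy)-4-hydroxycyclohexa-1,5-dien-1-yl]methyl benzoate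
Product: 13 [(3R,4S)-3-(benzoyloxy)-4-hydroxycyclohexa-1,5-dien-1-yl]methyl benzoate
Conditions: Candida antarctica lipase B (immobilised), vinyl acetate, t-BuOMe, 30 °C, stopped near half conversion
Reagents that add atoms: none
Why: Lipase-catalysed kinetic resolution by enantioselective transesterification: the empirical size rule for secondary alcohols, with the sp3 C5 side as the large and the vinylic C3 side as the medium substituent, predicts faster acetylation of the (3S,4R)-alcohol, so the wanted (3R,4S)-alcohol should remain and is separated from the acetate, and the neutral medium avoids benzoyl migration.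

Step 8
Reactants: 13 [(3R,4S)-3-(benzoyloxy)-4-hydroxycyclohexa-1,5-dien-1-yl]methyl benzoate
Product: 14 [(1R,4S,7R,8S)-8-(benzoyloxy)-7-hydroxy-2,3-dioxabicyclo[2.2.2]oct-5-en-5-yl]methyl benzoate
Conditions: O2, rose bengal (cat.), visible light, MeOH–CH2Cl2, −20 °C
Reagents that add atoms: dioxygen (as singlet oxygen), O=O
Why: [4+2] cycloaddition of singlet oxygen across C3 and C6 of the cyclohexa-1,3-diene should occur on the face opposite to the cis C4 hydroxyl and C5 benzoate (steric approach control, with methanol suppressing hydroxyl-directed attack), which sets C3 and C6 and moves the double bond to C1=C2.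

Step 9
Reactants: 14 [(1R,4S,7R,8S)-8-(benzoyloxy)-7-hydroxy-2,3-dioxabicyclo[2.2.2]oct-5-en-5-yl]methyl benzoate
Product: 15 [(3R,4S,5R,6S)-5-(benzoyloxy)-3,4,6-trihydroxycyclohex-1-en-1-yl]methyl benzoate
Conditions: thiourea, MeOH, 20 °C
Reagents that add atoms: none
Why: Thiourea reduction of a bicyclic endoperoxide cleaves only the O–O bond under neutral conditions to give the cis-1,4-diol, so no C–O bond is broken, all four stereocentres are retained and the benzoates and the alkene are untouched.

**Compound list**

1 | prop-2-yn-1-yl benzoate | C#CCOC(=O)c1ccccc1 | starting material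
2 | allyl bromide | C=CCBr | starting material
3 | (2E)-2-(bromomethylidene)pent-4-en-1-yl benzoate (Br cis to the allyl group) | Br/C=C(\CC=C)COC(=O)c1ccccc1 | intermediate
4 | (2E)-2-(bromomethylidene)-4-oxobutyl benzoate | Br/C=C(\CC=O)COC(=O)c1ccccc1 | intermediate
5 | (1E,3E)-3-[(benzoyloxy)methyl]-4-bromobuta-1,3-dien-1-yl benzoate | Br/C=C(\C=C\OC(=O)c1ccccc1)COC(=O)c1ccccc1 | intermediate
6 | (E)-1,2-bis(tributylstannyl)ethene | CCCC[Sn](CCCC)(CCCC)/C=C/[Sn](CCCC)(CCCC)CCCC | starting material
7 | (E)-2-(tributylstannyl)ethenyllithium | [Li]/C=C/[Sn](CCCC)(CCCC)CCCC | intermediate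
8 | lithium (E)-2-(tributylstannyl)ethenolate | [Li]O/C=C/[Sn](CCCC)(CCCC)CCCC | intermediate
9 | triethyl{[(E)-2-(tributylstannyl)ethenyl]oxy}silane | CC[Si](CC)(CC)O/C=C/[Sn](CCCC)(CCCC)CCCC | intermediate
10 | (1E,3E,5E)-3-[(benzoyloxy)methyl]-6-[(triethylsilyl)oxy]hexa-1,3,5-trien-1-yl benzoate (the two enol arms cis on the central double bond) | CC[Si](CC)(CC)O/C=C/C=C(\C=C\OC(=O)c1ccccc1)COC(=O)c1ccccc1 | intermediate
11 | rac-[(3R,4S)-3-(benzoyloxy)-4-[(triethylsilyl)oxy]cyclohexa-1,5-dien-1-yl]methyl benzoate (cis, racemate) | O=C(OCC1=C[C@@H](OC(=O)c2ccccc2)[C@@H](O[Si](CC)(CC)CC)C=C1)c1ccccc1 | intermediate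
12 | rac-[(3R,4S)-3-(benzoyloxy)-4-hydroxycyclohexa-1,5-dien-1-yl]methyl benzoate (cis, racemate) | O=C(OCC1=C[C@@H](OC(=O)c2ccccc2)[C@@H](O)C=C1)c1ccccc1 | intermediate
13 | [(3R,4S)-3-(benzoyloxy)-4-hydroxycyclohexa-1,5-dien-1-yl]methyl benzoate (single enantiomer) | O=C(OCC1=C[C@@H](OC(=O)c2ccccc2)[C@@H](O)C=C1)c1ccccc1 | intermediate
14 | [(1R,4S,7R,8S)-8-(benzoyloxy)-7-hydroxy-2,3-dioxabicyclo[2.2.2]oct-5-en-5-yl]methyl benzoate (peroxide bridge anti to the hydroxyl and benzoate) | O=C(OCC1=C[C@@H]2[C@H](O)[C@H](OC(=O)c3ccccc3)[C@H]1OO2)c1ccccc1 | intermediate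
15 | [(3R,4S,5R,6S)-5-(benzoyloxy)-3,4,6-trihydroxycyclohex-1-en-1-yl]methyl benzoate | O=C(OCC1=C[C@@H](O)[C@H](O)[C@H](OC(=O)c2ccccc2)[C@H]1O)c1ccccc1 | target

**Step count and risks**

Total step count: 9. Longest linear sequence: 8 steps (steps 1, 2, 3, 5, 6, 7, 8, 9); step 4 is the side branch to reagent 9.

Steps most likely to fail:

Step 5. Zerovalent palladium may ionise the allylic benzoate of the newly formed diene at the temperature of the ring closure, with loss of benzoic acid and aromatisation, or oxidative addition into the hindered bromoalkene may be too slow. The fallback is palladium-free and stepwise, and sets out from 3. Copper-catalysed Finkelstein exchange (NaI, CuI, N,N'-dimethylethylenediamine, dioxane, 110 °C) would give (2E)-2-(iodomethylidene)pent-4-en-1-yl benzoate F1. Lemieux–Johnson cleavage as in step 2 would give (2E)-2-(iodomethylidene)-4-oxobutyl benzoate F2, and enol benzoylation as in step 3 would give (1E,3E)-3-[(benzoyloxy)methyl]-4-iodobuta-1,3-dien-1-yl benzoate F3. Coupling of F3 with 9 mediated by stoichiometric copper thiophene-2-carboxylate (CuO2CC4H3S, monovalent copper) in NMP at 0 °C would give triene 10, which is isolated cold and then heated in toluene with no transition metal present. The fallback comes back to the route at 11.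

Step 7. The enzyme may discriminate the enantiomers poorly, or acylate the hindered carbinol next to the benzoate too slowly. The fallback sets out from 12 and separates the racemate by preparative chromatography on a chiral stationary phase (supercritical CO2 with 2-propanol), collecting the (3R,4S)-enantiomer. It comes back to the route at 13 and makes no new compound (F0).

Step 8. Singlet oxygen may attack with poor facial selectivity because the free C4 hydroxyl directs it to its own face, or an ene reaction may compete. The fallback sets out from 13 and relies on a bulky protecting group for facial control. Silylation (t-BuMe2SiCl, imidazole, DMF) would give [(3R,4S)-3-(benzoyloxy)-4-[(tert-butyldimethylsilyl)oxy]cyclohexa-1,5-dien-1-yl]methyl benzoate F4. Photooxygenation as in step 8 would give [(1R,4S,7R,8R)-8-(benzoyloxy)-7-[(tert-butyldimethylsilyl)oxy]-2,3-dioxabicyclo[2.2.2]oct-5-en-5-yl]methyl benzoate F5. Thiourea reduction would give [(3R,4S,5R,6S)-5-(benzoyloxy)-4-[(tert-butyldimethylsilyl)oxy]-3,6-dihydroxycyclohex-1-en-1-yl]methyl benzoate F6, and desilylation with HF·pyridine in THF comes back to the route at 15.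

Further compounds
F1 | step 5 | (2E)-2-(iodomethylidene)pent-4-en-1-yl benzoate | I/C=C(\CC=C)COC(=O)c1ccccc1
F2 | step 5 | (2E)-2-(iodomethylidene)-4-oxobutyl benzoate | I/C=C(\CC=O)COC(=O)c1ccccc1
F3 | step 5 | (1E,3E)-3-[(benzoyloxy)methyl]-4-iodobuta-1,3-dien-1-yl benzoate | I/C=C(\C=C\OC(=O)c1ccccc1)COC(=O)c1ccccc1
F0 | step 7 | none | none
F4 | step 8 | [(3R,4S)-3-(benzoyloxy)-4-[(tert-butyldimethylsilyl)oxy]cyclohexa-1,5-dien-1-yl]methyl benzoate | O=C(OCC1=C[C@@H](OC(=O)c2ccccc2)[C@@H](O[Si](C)(C)C(C)(C)C)C=C1)c1ccccc1
F5 | step 8 | [(1R,4S,7R,8R)-8-(benzoyloxy)-7-[(tert-butyldimethylsilyl)oxy]-2,3-dioxabicyclo[2.2.2]oct-5-en-5-yl]methyl benzoate | O=C(OCC1=C[C@@H]2[C@H](O[Si](C)(C)C(C)(C)C)[C@H](OC(=O)c3ccccc3)[C@H]1OO2)c1ccccc1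
F6 | step 8 | [(3R,4S,5R,6S)-5-(benzoyloxy)-4-[(tert-butyldimethylsilyl)oxy]-3,6-dihydroxycyclohex-1-en-1-yl]methyl benzoate | O=C(OCC1=C[C@@H](O)[C@H](O[Si](C)(C)C(C)(C)C)[C@H](OC(=O)c2ccccc2)[C@H]1O)c1ccccc1
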